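## Analysis of the target

Target 13 is an open-chain diarylheptanoid. Its heptane chain is numbered here C1 to C7 from the acetate end. It carries a 3,4-dihydroxyphenyl ring on each terminus (ring A on C1, ring B on C7), an acetoxy group on C3 (O3) and a free hydroxyl on C5 (O5).

The SMILES reads as 3R,5R, which in this chain is the 1,3-anti relation. The parent diol is C2-symmetric, so O3 and O5 are homotopic and a 1,3-acetyl shift only regenerates 13.

The stereocentres are hard to set by reagent control, because each carbinol carbon lies between two unbranched CH2 groups that differ only several atoms away. The second difficulty is chemoselectivity: exactly one of six hydroxyl groups, and one of two equivalent secondary ones, must carry the acetyl group.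

The catechols oxidise readily in air, above all under base, and the secondary acetate does not survive hydride or strong nucleophiles. The last step must therefore be neutral or weakly acidic, and reductive rather than oxidative.

The plan exploits the position of C1. It is a benzylic CH2 para to the 4-oxygen of ring A and stands 1,5 to O5. O5–C5–C4–C3–C2–C1 is therefore a latent oxane ring whose C1–O5 bond would be a benzylic ether that hydrogenolysis removes without trace.

In that ring C3 is position 4 and C5 is position 6. The 3,5-anti relation becomes the all-equatorial cis arrangement, O5 is masked as the ring oxygen, and O3 is the site at which a Prins cation takes up its nucleophile.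

## Retrosynthetic reasoning

**From 13 back to 11 (through 12).** The first move makes a bond instead of cutting one. O5 is joined to C1 and the four phenols are benzylated, which gives oxane 11.
- C1–O5 is of the same bond type as the four protecting-group bonds. The forward reaction is one hydrogenolysis that cleaves five benzylic C–O bonds and nothing else, since C3–O and C5–O are not benzylic.
- The two oxygens that are equivalent in the diol become an ester oxygen and a ring ether.
- The acyclic 1,3-anti problem becomes a ring problem.
- The extra stereocentre at C1 is sacrificial.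

**From 11 back to 7 and 8 (through 10 and 9).** Three bonds are cut together: C1–C2, C1–O5 and C3–O(acetyl). This is the Prins retron.
- In 13 the C1–C2 bond is a CH2–CH2 bond without any handle. In 11 it is exactly the bond that an alkene forms with an oxocarbenium ion.
- The cut splits the skeleton into two halves of equal size. Half 8 is commercial, and half 7 keeps only one stereocentre.
- The forward reaction has to close the ring through a chair and take up acetate equatorially.
- The roles are assigned so that ring A sits on the aldehyde carbon and C5 is the carbinol. The reverse assignment would put the controlling stereocentre at a benzylic carbon next to an electron-rich ring, where ionisation erases it. With the chosen pairing the information rests at the non-ionisable C5, and the conjugated cation 9 is the resting state.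

**From 7 back to 4 and 5 (through 6).** The C4–C5 bond is cut. A catalytic asymmetric allylation of an unbranched aldehyde is a dependable way to set an isolated carbinol of this kind. It delivers C2–C4 with the terminal alkene that the key step needs. This is the only absolute stereocontrol in the route.

**From 4 back to 1 and 2 (through 3).** The bond between ring B and C7 is cut. A Heck arylation of 2 with isomerisation gives the 3-arylpropanal in one step and at the right oxidation level, so no redox adjustment is needed.

Origin of the atoms in 13:

| Atoms | Source |
|---|---|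
| Ring A and C1 | 8 |
| C2–C4 | 5 |
| C5–C7 | 2 |
| Ring B | 1 |
| Acetyl group | the acetate taken up in the key step |

## Alternatives that were turned down

Alternative 1: the textbook route.
- **Disconnection:** the two C–H bonds at C3 and C5, back to the achiral symmetric β-diketone A1.
- **Forward key step:** Noyori hydrogenation of A1 with RuCl2[(R)-BINAP]. It sets both centres as a group and should give the C2-symmetric anti diol A2, with amplification of enantiomeric purity in the second reduction. Monoacetylation and debenzylation follow.
- **Why turned down:** the stereochemical elegance ends in the one compound in which O3 and O5 are homotopic. Acetylation of A2 is statistical or needs a detour through a cyclic orthoacetate. The key step forms no C–C bond, so the whole chain of A1 must be assembled first, under conditions that spare four benzyl ethers. The count comes to about six steps, and this is the plan most chemists would draw first.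

Alternative 2: Evans–Tishchenko route.
- **Disconnection:** the C5–H bond and the O3–acetyl bond together, back to β-hydroxy ketone A4. A4 is itself cut at the aldol bond next to the carbinol, into aldehyde 4 and methyl ketone A3.
- **Forward key step:** Evans–Tishchenko reaction of A4 with ethanal A5 and a catalyst derived from SmI2. A hemiacetal forms and passes hydride intramolecularly to the ketone, which gives the anti relation. The acetyl group stays on the old hydroxyl.
- **Why turned down:** the step solves the oxygen differentiation but forms no C–C bond. It moves the whole absolute-configuration problem onto an acetate-type aldol between two unbranched, enolisable partners. There the enolate has no α-substituent and the aldehyde no branching to organise the transition state. A4 is also prone to retro-aldol cleavage and dehydration, and A3 needs its own preparation. The count is six to seven steps.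

Alternative 3: two-directional epoxide opening.
- **Disconnection:** C1–C2 and C6–C7 at once, back to the C2-symmetric bis-epoxide A6 and two equivalents of the benzylic organometallic A7.
- **Forward key step:** double copper-catalysed opening of A6 at both terminal carbons. It gives A2 with both centres inherited from A6.
- **Why turned down:** A6 is a volatile C5 compound that needs its own multistep asymmetric preparation, so the precursor costs what the key step wins. A7 is an electron-rich benzylic Grignard reagent, a class that tends mechanistically to Wurtz-type homocoupling on formation. The route ends again at A2, with the monoacetylation problem untouched.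

Key step: step 3

Remark: compounds 1, 2, 5 and 8 are taken to be catalogue chemicals. The locants C1 to C7, O3, O5, ring A and ring B of 13 are used for all intermediates.

## Steps

Step 1
Reactants: 1 4-bromo-1,2-bis(benzyloxy)benzene; 2 prop-2-en-1-ol (allyl alcohol)
Product: 4 3-[3,4-bis(benzyloxy)phenyl]propanal, via enol 3 (not isolated)
Conditions: Pd(OAc)2 (cat.), n-Bu4NCl, NaHCO3, DMF, 90 °C
Reagents that add atoms: none
Why: Heck arylation of an allylic alcohol: zerovalent palladium inserts into the C–Br bond of 1, the aryl group adds to the terminal alkene carbon of 2, and β-hydride elimination towards the carbinol carbon gives enol 3, which tautomerises to 4. NaHCO3 is too weak a base to start aldol condensation of 4, and the benzyl ethers are inert.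

Step 2
Reactants: 4 3-[3,4-bis(benzyloxy)phenyl]propanal; 5 allyltributylstannane
Product: 7 (3R)-1-[3,4-bis(benzyloxy)phenyl]hex-5-en-3-ol, via tributylstannyl ether 6 (not isolated)
Conditions: Ti(OiPr)4 (10 mol %), (S)-BINOL (20 mol %), 4 Å MS, CH2Cl2, −20 °C; then sat. aq. NaHCO3
Reagents that add atoms: none
Why: Keck asymmetric allylation: the BINOL–titanium Lewis acid binds 4 and leaves one carbonyl face open to 5, and with (S)-BINOL unbranched aliphatic aldehydes give the R carbinol (allyl ranks above the arylethyl chain), which is C5 of 13. Stannyl ether 6 is hydrolysed on work-up.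

Step 3
Reactants: 7 (3R)-1-[3,4-bis(benzyloxy)phenyl]hex-5-en-3-ol; 8 3,4-bis(benzyloxy)benzaldehyde
Product: 11 (2R,4S,6R)-2-[3,4-bis(benzyloxy)phenyl]-6-{2-[3,4-bis(benzyloxy)phenyl]ethyl}oxan-4-yl acetate, via oxocarbenium ion 9 (not isolated), via oxan-4-yl cation 10 (not isolated)
Conditions: BF3·OEt2, AcOH, TMSOAc, slight excess of 8, CH2Cl2–cyclohexane, 0 °C; aq. NaHCO3 quench
Reagents that add atoms: acetic acid, CC(=O)O; trimethylsilyl acetate, CC(=O)O[Si](C)(C)C (carrier of the same acetate unit and water scavenger)
Why: This is a Prins cyclisation with acetate capture, and its closest known reaction type is the BF3·OEt2/AcOH-promoted union of homoallylic alcohols and aryl aldehydes to all-cis 2,6-disubstituted oxan-4-yl acetates. Alcohol 7 and aldehyde 8 condense to the (E)-oxocarbenium ion 9, the terminal alkene carbon C2 attacks C1, and the secondary cation 10 is captured by acetate at C3, so that C1–C2, C1–O5 and C3–O are all formed and the two halves of the skeleton are joined in one operation. The oxane ring closes in a 6-endo-trig mode (endo to both the C2=C3 and the C1=O5 π bond) through a chair. The only stereocentre present, C5, controls everything, because its arylethyl chain sits equatorial and so selects one of the two chairs. C1 is set by the E geometry of 9, which places ring A equatorial and cis to the C5 chain. C3 is set by equatorial attack on 10, whose C3–H bond is held pseudo-axial by delocalisation of the cation into the ring framework, and this puts the acetate cis to the C5 chain on the ring, that is 3,5-anti in the open chain. The step needs cyclisation and capture to outrun 2-oxonia-Cope rearrangement and hydrolytic side-chain exchange, which would move the stereochemical information to the ionisable benzylic carbon; the chosen pairing keeps 9, conjugated with ring A, as the more stable Cope isomer, only 8 is on offer as aldehyde, and TMSOAc removes the water of condensation and stray fluoride while BF3·OEt2 acts only as the Lewis acid. O5 is locked as the ring oxygen while O3 arrives acetylated, so no hydroxyl group ever has to be told from another, and epimerisation at C1 is harmless because C1 becomes CH2 in step 4.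

Step 4
Reactants: 11 (2R,4S,6R)-2-[3,4-bis(benzyloxy)phenyl]-6-{2-[3,4-bis(benzyloxy)phenyl]ethyl}oxan-4-yl acetate
Product: 13 (3R,5R)-1,7-bis(3,4-dihydroxyphenyl)-5-hydroxyheptan-3-yl acetate (CNP0132541.1), via tetraphenol 12 (not isolated)
Conditions: H2 (5 bar), Pd(OH)2/C, EtOAc–AcOH (4:1), 40 °C; filtration and concentration under argon
Reagents that add atoms: none
Why: Catalytic hydrogenolysis of benzylic C–O bonds: the four aryl benzyl ethers should go first (12), then the ring C1–O5 bond, a secondary benzylic ether now activated by the free para hydroxyl of ring A, as is known for 2-aryl cyclic ethers of the lignan type. C3–O and C5–O are not benzylic and keep their configuration, AcOH cannot transesterify the acetate, and acetyl migration between O3 and O5 is degenerate.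

## Compound list

1 | 4-bromo-1,2-bis(benzyloxy)benzene | Brc1ccc(OCc2ccccc2)c(OCc2ccccc2)c1 | starting material
2 | prop-2-en-1-ol (allyl alcohol) | C=CCO | starting material
3 | 3-[3,4-bis(benzyloxy)phenyl]prop-1-en-1-ol (enol, alkene geometry not defined) | OC=CCc1ccc(OCc2ccccc2)c(OCc2ccccc2)c1 | intermediate
4 | 3-[3,4-bis(benzyloxy)phenyl]propanal | O=CCCc1ccc(OCc2ccccc2)c(OCc2ccccc2)c1 | intermediate
5 | allyltributylstannane | C=CC[Sn](CCCC)(CCCC)CCCC | starting material
6 | tributylstannyl ether of (3R)-1-[3,4-bis(benzyloxy)phenyl]hex-5-en-3-ol | C=CC[C@H](O[Sn](CCCC)(CCCC)CCCC)CCc1ccc(OCc2ccccc2)c(OCc2ccccc2)c1 | intermediate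
7 | (3R)-1-[3,4-bis(benzyloxy)phenyl]hex-5-en-3-ol | C=CC[C@H](O)CCc1ccc(OCc2ccccc2)c(OCc2ccccc2)c1 | intermediate
8 | 3,4-bis(benzyloxy)benzaldehyde | O=Cc1ccc(OCc2ccccc2)c(OCc2ccccc2)c1 | starting material
9 | (E)-oxocarbenium ion from 7 and 8 (R at C5) | C=CC[C@@H](CCc1ccc(OCc2ccccc2)c(OCc2ccccc2)c1)/[O+]=C/c1ccc(OCc2ccccc2)c(OCc2ccccc2)c1 | intermediate
10 | 2,6-cis-2-[3,4-bis(benzyloxy)phenyl]-6-{2-[3,4-bis(benzyloxy)phenyl]ethyl}oxan-4-yl cation | [CH+]1C[C@H](c2ccc(OCc3ccccc3)c(OCc3ccccc3)c2)O[C@H](CCc2ccc(OCc3ccccc3)c(OCc3ccccc3)c2)C1 | intermediate
11 | (2R,4S,6R)-2-[3,4-bis(benzyloxy)phenyl]-6-{2-[3,4-bis(benzyloxy)phenyl]ethyl}oxan-4-yl acetate (all-cis) | CC(=O)O[C@@H]1C[C@H](c2ccc(OCc3ccccc3)c(OCc3ccccc3)c2)O[C@H](CCc2ccc(OCc3ccccc3)c(OCc3ccccc3)c2)C1 | intermediate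
12 | (2R,4S,6R)-2-(3,4-dihydroxyphenyl)-6-[2-(3,4-dihydroxyphenyl)ethyl]oxan-4-yl acetate | CC(=O)O[C@@H]1C[C@H](c2ccc(O)c(O)c2)O[C@H](CCc2ccc(O)c(O)c2)C1 | intermediate
13 | (3R,5R)-1,7-bis(3,4-dihydroxyphenyl)-5-hydroxyheptan-3-yl acetate | CC(=O)O[C@H](CCc1ccc(O)c(O)c1)C[C@H](O)CCc1ccc(O)c(O)c1 | target

## Step count and least certain steps

Total step count: 4. Longest linear sequence: 4 (1 → 4 → 7 → 11 → 13).

**Step 3 (key step).**
- The most likely failure is loss of enantiomeric purity and scrambling of the side chains. The cyclisation is reversible at the cation stage, and a 2-oxonia-Cope rearrangement transfers the stereochemical information from C5 to the benzylic C1. There, ionisation next to the electron-rich ring A, or hydrolysis and recombination, can erase it.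
- The aryl-stabilised cation is also a weak electrophile, so ring closure may be slow. That leaves room for Friedel–Crafts capture by ring B or for fluoride capture at C3.
- The fallback sets out from 7 and 8 and comes back at 11. It makes the O5–C1 bond first and generates the cation without free aldehyde or water. Pinnick oxidation of 8 (NaClO2, NaH2PO4, 2-methylbut-2-ene) gives 3,4-bis(benzyloxy)benzoic acid F1. Steglich esterification of F1 with 7 (DCC, DMAP) gives the homoallylic benzoate F2. Reductive acetylation (i-Bu2AlH at −78 °C, then Ac2O, pyridine, DMAP) gives the α-acetoxy ether F3 as a mixture at the acetal carbon. Ionisation of F3 (BF3·OEt2, AcOH, low temperature) releases 9 as an ion pair. The acetate that leaves C1 is the one taken up at C3, so F3 to 11 is an isomerisation with no exchange partner in the flask.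

**Step 4.**
- The ring C1–O5 bond is a cyclic secondary benzylic ether and is cleaved more slowly than aryl benzyl ethers, so the reaction may stall after debenzylation.
- Forcing it with more acid or heat invites elimination towards C2, followed by hydrogenolytic loss of the then allylic acetate.
- The fallback sets out from 11 and comes back at 13. It separates the two tasks. Ionic hydrogenation (Et3SiH, BF3·OEt2, CH2Cl2, −40 to 0 °C) opens the electron-rich benzylic ether to the dialkoxybenzyl cation, and the silane reduces it. After aqueous work-up this gives (3R,5R)-1,7-bis[3,4-bis(benzyloxy)phenyl]-5-hydroxyheptan-3-yl acetate F4. Ordinary debenzylation (H2, 1 bar, Pd/C, EtOAc, room temperature) then has only aryl benzyl ethers to cleave.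

**Step 1.**
- Oxidative addition to the electron-rich aryl bromide is slow.
- Insertion with the opposite regiochemistry would give the branched aldehyde.
- Prolonged heating may start self-condensation of the product.
- The fallback sets out from 1 and comes back at 4. It replaces the palladium chemistry by a polar C–C bond formation. Bromine–lithium exchange (n-BuLi, THF, −78 °C) gives [3,4-bis(benzyloxy)phenyl]lithium F5. This opens oxetane in the presence of BF3·OEt2 and, after an aq. NH4Cl quench, gives 3-[3,4-bis(benzyloxy)phenyl]propan-1-ol F6. Oxidation with Dess–Martin periodinane gives 4.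

## Further compounds

F1 | step 3 | 3,4-bis(benzyloxy)benzoic acid | O=C(O)c1ccc(OCc2ccccc2)c(OCc2ccccc2)c1
F2 | step 3 | (3R)-1-[3,4-bis(benzyloxy)phenyl]hex-5-en-3-yl 3,4-bis(benzyloxy)benzoate | C=CC[C@H](OC(=O)c1ccc(OCc2ccccc2)c(OCc2ccccc2)c1)CCc1ccc(OCc2ccccc2)c(OCc2ccccc2)c1
F3 | step 3 | [3,4-bis(benzyloxy)phenyl]{[(3R)-1-[3,4-bis(benzyloxy)phenyl]hex-5-en-3-yl]oxy}methyl acetate (both epimers at the acetal carbon) | C=CC[C@H](OC(OC(C)=O)c1ccc(OCc2ccccc2)c(OCc2ccccc2)c1)CCc1ccc(OCc2ccccc2)c(OCc2ccccc2)c1
F4 | step 4 | (3R,5R)-1,7-bis[3,4-bis(benzyloxy)phenyl]-5-hydroxyheptan-3-yl acetate | CC(=O)O[C@H](CCc1ccc(OCc2ccccc2)c(OCc2ccccc2)c1)C[C@H](O)CCc1ccc(OCc2ccccc2)c(OCc2ccccc2)c1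
F5 | step 1 | [3,4-bis(benzyloxy)phenyl]lithium | [Li]c1ccc(OCc2ccccc2)c(OCc2ccccc2)c1
F6 | step 1 | 3-[3,4-bis(benzyloxy)phenyl]propan-1-ol | OCCCc1ccc(OCc2ccccc2)c(OCc2ccccc2)c1
A1 | alternative 1 | 1,7-bis[3,4-bis(benzyloxy)phenyl]heptane-3,5-dione | O=C(CCc1ccc(OCc2ccccc2)c(OCc2ccccc2)c1)CC(=O)CCc1ccc(OCc2ccccc2)c(OCc2ccccc2)c1
A2 | alternative 1 | (3R,5R)-1,7-bis[3,4-bis(benzyloxy)phenyl]heptane-3,5-diol | O[C@H](CCc1ccc(OCc2ccccc2)c(OCc2ccccc2)c1)C[C@H](O)CCc1ccc(OCc2ccccc2)c(OCc2ccccc2)c1
A3 | alternative 2 | 4-[3,4-bis(benzyloxy)phenyl]butan-2-one | CC(=O)CCc1ccc(OCc2ccccc2)c(OCc2ccccc2)c1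
A4 | alternative 2 | (5R)-1,7-bis[3,4-bis(benzyloxy)phenyl]-5-hydroxyheptan-3-one | O[C@H](CCc1ccc(OCc2ccccc2)c(OCc2ccccc2)c1)CC(=O)CCc1ccc(OCc2ccccc2)c(OCc2ccccc2)c1
A5 | alternative 2 | ethanal | CC=O
A6 | alternative 3 | (2S,4S)-1,2:4,5-diepoxypentane | C1O[C@H]1C[C@H]1CO1
A7 | alternative 3 | 3,4-bis(benzyloxy)benzylmagnesium chloride | Cl[Mg]Cc1ccc(OCc2ccccc2)c(OCc2ccccc2)c1
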